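**Strategy**

The target is a (3R)-isoflavanone whose pyranone ring (ring C: O1, C2, C3, C4, C4a, C8a) carries ring B on C3, the carbon lying between C2 and the C4 carbonyl. Removing C3 with its aryl group leaves a benzofuran-3(2H)-one, so the route inserts exactly this carbon: an aryl(chloro)carbene is added across the C2=C3 enol ether bond of a 3-silyloxybenzofuran and the adduct opens to the six-membered 4-pyranone (an isoflavone) in one operation. Asymmetric transfer hydrogenation with dynamic kinetic resolution and reoxidation then set C3, and a final aromatic Claisen rearrangement of a 7-O-(1,1-dimethylallyl) ether releases the 7-hydroxyl and the 8-prenyl group together.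

Key step: step 6

Remark: tert-butyl (2-methylbut-3-en-2-yl) carbonate is taken as a purchasable reagent; if it is not in stock it is one step from 2-methylbut-3-en-2-ol and Boc2O.

**Route**

Step 1
Reactants: 1 6-hydroxy-1-benzofuran-3(2H)-one; 2 tert-butyl (2-methylbut-3-en-2-yl) carbonate
Product: 3 6-[(2-methylbut-3-en-2-yl)oxy]-1-benzofuran-3(2H)-one
Conditions: Pd(PPh3)4 (2 mol%), 2 (1.05 equiv), THF, 0 °C
Reagents that add atoms: none
Why: Tsuji–Trost O-allylation, in which zerovalent palladium ionises 2 with loss of CO2 and the phenoxide (formed by the released tert-butoxide) attacks the 1,1-dimethylallyl complex at its more substituted terminus, the kinetic site for oxygen nucleophiles and the known outcome for acyl-substituted phenols; low temperature and near-stoichiometric 2 should spare the C2 methylene and prevent isomerisation to the linear ether.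

Step 2
Reactants: 3 6-[(2-methylbut-3-en-2-yl)oxy]-1-benzofuran-3(2H)-one
Product: 4 tert-butyl(dimethyl)({6-[(2-methylbut-3-en-2-yl)oxy]-1-benzofuran-3-yl}oxy)silane
Conditions: TBSOTf, Et3N (excess), CH2Cl2, −78 to 0 °C
Reagents that add atoms: tert-butyldimethylsilyl trifluoromethanesulfonate, CC(C)(C)[Si](C)(C)OS(=O)(=O)C(F)(F)F
Why: Soft enolisation and O-silylation, favoured because the enol of this ketone is an aromatic 3-hydroxybenzofuran; the excess amine keeps the medium non-acidic for the tertiary allyl ether.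

Step 3
Reactants: 5 2,2-dimethyl-2H-chromene-6-carbonitrile
Product: 6 2,2-dimethylchroman-6-carbonitrile
Conditions: H2 (1 atm), Pd/C, EtOAc, rt
Reagents that add atoms: none
Why: Heterogeneous catalytic hydrogenation should saturate the styrene-type C3=C4 bond well before the aryl nitrile is touched at atmospheric pressure.

Step 4
Reactants: 6 2,2-dimethylchroman-6-carbonitrile
Product: 8 2,2-dimethylchroman-6-carboximidamide hydrochloride, via lithium bis(trimethylsilyl)amidinate 7 (not isolated)
Conditions: LiN(SiMe3)2, THF, 0 °C to rt; then HCl (4 M in dioxane), 0 °C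
Reagents that add atoms: lithium bis(trimethylsilyl)amide, [Li+].C[Si](C)(C)[N-][Si](C)(C)C; hydrogen chloride, Cl
Why: Nucleophilic addition of the silylamide to the nitrile gives amidinate 7, and anhydrous HCl cleaves both N–Si bonds to leave the amidinium chloride (standard nitrile-to-amidine conversion).

Step 5
Reactants: 8 2,2-dimethylchroman-6-carboximidamide hydrochloride
Product: 10 3-chloro-3-(2,2-dimethylchroman-6-yl)-3H-diazirine, via N,N'-dichloroamidine 9 (not isolated)
Conditions: NaOCl (aq), LiCl, DMSO/pentane, 0 °C to rt, dark; used promptly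
Reagents that add atoms: sodium hypochlorite, [Na+].[O-]Cl
Why: Graham oxidation, in which hypochlorite chlorinates both amidine nitrogens (9), base-induced N–N closure follows and chloride returns to carbon to give the 3-aryl-3-chlorodiazirine, as is known for 4-alkoxybenzamidines.

Step 6
Reactants: 4 tert-butyl(dimethyl)({6-[(2-methylbut-3-en-2-yl)oxy]-1-benzofuran-3-yl}oxy)silane; 10 3-chloro-3-(2,2-dimethylchroman-6-yl)-3H-diazirine
Product: 14 3-(2,2-dimethylchroman-6-yl)-7-[(2-methylbut-3-en-2-yl)oxy]-4H-chromen-4-one, via aryl(chloro)carbene 11 (not isolated), via chlorocyclopropane adduct 12 (not isolated), via 4-silyloxybenzopyrylium chloride 13 (not isolated)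
Conditions: 10 added slowly, Na2CO3, 4 Å molecular sieves, MeCN, 50 °C, dark
Reagents that add atoms: none
Why: Thermolysis of 10 releases N2 and the singlet aryl(chloro)carbene 11, which adds in a concerted (2+1) fashion to the most nucleophilic π bond of 4, the C2=C3 silyl enol ether bond of the furan ring (benzofuran numbering), and so closes the transient cyclopropane of 12. Ionisation of the benzylic C–Cl bond, assisted by the 4-alkoxyaryl group, O1 and the silyloxy group, is coupled to disrotatory electrocyclic opening of the former C2–C3 bond, so the five-membered ring becomes the six-membered aromatic 4-silyloxy-1-benzopyrylium ion of 13 by ring expansion and not by cyclisation of a chain, and chloride then removes the silyl group to leave the 4-pyranone carbonyl. The closest known reaction types are the Ciamician–Dennstedt-type one-carbon insertion of aryl chlorodiazirines into indoles, pyrroles and indenes and the dihalocarbene ring expansion of cyclic silyl enol ethers to the homologous α-haloenones. No stereocentre is formed, since C3 is trigonal in 14, and both diastereomers of 12 should converge because the stabilised cation does not depend on a concerted departure of an endo chloride. The step needs chemoselectivity for the enol ether bond over the monosubstituted alkene of the allyl ether and over the arene rings, which the high nucleophilicity of the silyloxyfuran and the absence of a prenyl group at this stage should secure, and the temperature stays below the onset of the Claisen rearrangement. Regiochemistry is inherent, because the carbene carbon can only enter between C2 and the silyloxy-bearing carbon, so the aryl group ends on the new C3 (chromone numbering) flanked by C2–H and the C4 carbonyl.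

Step 7
Reactants: 14 3-(2,2-dimethylchroman-6-yl)-7-[(2-methylbut-3-en-2-yl)oxy]-4H-chromen-4-one
Product: 16 (3R,4R)-3-(2,2-dimethylchroman-6-yl)-7-[(2-methylbut-3-en-2-yl)oxy]chroman-4-ol (cis), via racemising isoflavanone 15 (not isolated)
Conditions: RuCl[(R,R)-TsDPEN](p-cymene) (3 mol%), HCO2H/Et3N (1:2), EtOAc, 40 °C
Reagents that add atoms: none
Why: Noyori–Ikariya asymmetric transfer hydrogenation of an isoflavone, in which conjugate reduction gives isoflavanone 15 whose C3 epimerises through the enol in the amine-rich medium, while the (R,R) catalyst reduces the C4 carbonyl to the 4R alcohol (sense as for 1-tetralone) and delivers hydride anti to the C3 aryl group, so dynamic kinetic resolution should funnel the material to the cis-(3R,4R) alcohol; the terminal alkene and the tertiary allyl ether are inert to the ruthenium hydride.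

Step 8
Reactants: 16 (3R,4R)-3-(2,2-dimethylchroman-6-yl)-7-[(2-methylbut-3-en-2-yl)oxy]chroman-4-ol
Product: 17 (3R)-3-(2,2-dimethylchroman-6-yl)-7-[(2-methylbut-3-en-2-yl)oxy]chroman-4-one
Conditions: Dess–Martin periodinane, NaHCO3, CH2Cl2, 0 °C; rapid filtration through neutral silica
Reagents that add atoms: none
Why: Dess–Martin oxidation of the benzylic secondary alcohol is fast and essentially neutral under bicarbonate buffering, so the C3 centre set in step 7 should be carried into the ketone without enolisation, and alkene and allyl ether are untouched.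

Step 9
Reactants: 17 (3R)-3-(2,2-dimethylchroman-6-yl)-7-[(2-methylbut-3-en-2-yl)oxy]chroman-4-one
Product: 19 (3R)-3-(2,2-dimethylchroman-6-yl)-7-hydroxy-8-(3-methylbut-2-en-1-yl)chroman-4-one, via ortho-dienone 18 (not isolated)
Conditions: toluene (degassed), 120 °C, sealed tube
Reagents that add atoms: none
Why: Aromatic Claisen rearrangement, in which the (3,3) shift of the 1,1-dimethylallyl aryl ether delivers the allyl terminus to C8, the ortho position between the two ring oxygens that is favoured in 7-allyloxybenzopyranones, and dienone 18 tautomerises to the phenol bearing a normal prenyl group; no acid, base or reagent is present, so C3 should not enolise and the ortho-prenylphenol should not cyclise.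

**Compound list**

1 | 6-hydroxy-1-benzofuran-3(2H)-one | O=C1COc2cc(O)ccc12 | starting material
2 | tert-butyl (2-methylbut-3-en-2-yl) carbonate | C=CC(C)(C)OC(=O)OC(C)(C)C | starting material
3 | 6-[(2-methylbut-3-en-2-yl)oxy]-1-benzofuran-3(2H)-one | C=CC(C)(C)Oc1ccc2C(=O)COc2c1 | intermediate
4 | tert-butyl(dimethyl)({6-[(2-methylbut-3-en-2-yl)oxy]-1-benzofuran-3-yl}oxy)silane | C=CC(C)(C)Oc1ccc2c(O[Si](C)(C)C(C)(C)C)coc2c1 | intermediate
5 | 2,2-dimethyl-2H-chromene-6-carbonitrile | N#Cc1ccc2OC(C)(C)C=Cc2c1 | starting material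
6 | 2,2-dimethylchroman-6-carbonitrile | N#Cc1ccc2OC(C)(C)CCc2c1 | intermediate
7 | lithium N,N'-bis(trimethylsilyl)-2,2-dimethylchroman-6-carboximidamidate | [Li+].C[Si](C)(C)N=C([N-][Si](C)(C)C)c1ccc2OC(C)(C)CCc2c1 | intermediate (not isolated)
8 | 2,2-dimethylchroman-6-carboximidamide hydrochloride | [Cl-].NC(=[NH2+])c1ccc2OC(C)(C)CCc2c1 | intermediate
9 | N,N'-dichloro-2,2-dimethylchroman-6-carboximidamide | ClN=C(NCl)c1ccc2OC(C)(C)CCc2c1 | intermediate (not isolated)
10 | 3-chloro-3-(2,2-dimethylchroman-6-yl)-3H-diazirine | ClC1(N=N1)c1ccc2OC(C)(C)CCc2c1 | intermediate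
11 | chloro(2,2-dimethylchroman-6-yl)carbene | Cl[C]c1ccc2OC(C)(C)CCc2c1 | intermediate (not isolated)
12 | 1-chloro-1-(2,2-dimethylchroman-6-yl)-6b-[(tert-butyldimethylsilyl)oxy]-4-[(2-methylbut-3-en-2-yl)oxy]-1a,6b-dihydro-1H-cyclopropa[b][1]benzofuran (diastereomer mixture) | ClC1(c2ccc3OC(C)(C)CCc3c2)C2Oc3cc(OC(C)(C)C=C)ccc3C12O[Si](C)(C)C(C)(C)C | intermediate (not isolated)
13 | 4-[(tert-butyldimethylsilyl)oxy]-3-(2,2-dimethylchroman-6-yl)-7-[(2-methylbut-3-en-2-yl)oxy]-1-benzopyrylium chloride | [Cl-].C=CC(C)(C)Oc1ccc2c(O[Si](C)(C)C(C)(C)C)c(-c3ccc4OC(C)(C)CCc4c3)c[o+]c2c1 | intermediate (not isolated)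
14 | 3-(2,2-dimethylchroman-6-yl)-7-[(2-methylbut-3-en-2-yl)oxy]-4H-chromen-4-one | O=c1c(-c2ccc3OC(C)(C)CCc3c2)coc2cc(OC(C)(C)C=C)ccc12 | intermediate
15 | 3-(2,2-dimethylchroman-6-yl)-7-[(2-methylbut-3-en-2-yl)oxy]chroman-4-one, racemising at C3 | O=C1C(c2ccc3OC(C)(C)CCc3c2)COc2cc(OC(C)(C)C=C)ccc12 | intermediate (not isolated)
16 | (3R,4R)-3-(2,2-dimethylchroman-6-yl)-7-[(2-methylbut-3-en-2-yl)oxy]chroman-4-ol (cis) | O[C@@H]1[C@H](c2ccc3OC(C)(C)CCc3c2)COc2cc(OC(C)(C)C=C)ccc12 | intermediate
17 | (3R)-3-(2,2-dimethylchroman-6-yl)-7-[(2-methylbut-3-en-2-yl)oxy]chroman-4-one | O=C1[C@H](c2ccc3OC(C)(C)CCc3c2)COc2cc(OC(C)(C)C=C)ccc12 | intermediate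
18 | (3R)-3-(2,2-dimethylchroman-6-yl)-8-(3-methylbut-2-en-1-yl)-2,3-dihydro-4H-chromene-4,7(8H)-dione (ortho-dienone, C8 undefined) | CC(C)=CCC1C(=O)C=CC2=C1OC[C@@H](c1ccc3c(c1)CCC(C)(C)O3)C2=O | intermediate (not isolated)
19 | (3R)-3-(2,2-dimethylchroman-6-yl)-7-hydroxy-8-(3-methylbut-2-en-1-yl)chroman-4-one | CC(C)=CCc1c(O)ccc2c1OC[C@@H](c1ccc3c(c1)CCC(C)(C)O3)C2=O | target

**Step count**

Total: 9 steps. Longest linear sequence: 7 steps (5 to 19 through steps 3, 4, 5, 6, 7, 8 and 9).

**Steps most likely to fail**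

Step 6. The electron-rich chlorodiazirine may decompose before the carbene is captured, the carbene may be diverted to the terminal alkene, or the enol ether may be desilylated by adventitious acid. The fallback sets out from 1 and comes back at 14; it keeps the furan-to-pyranone ring expansion but brings in the aryl group by cross-coupling. Compound 1 is silylated twice (TIPSOTf, Et3N, CH2Cl2) to 3,6-bis(triisopropylsilyloxy)-1-benzofuran F1. Dibromocarbene (CHBr3, KOtBu, hexane, −30 °C to rt) adds to the enol ether bond to give dibromocyclopropane adduct F2, which is not isolated and opens with loss of the bromosilane to 3-bromo-7-(triisopropylsilyloxy)-4H-chromen-4-one F3; this is the known dihalocarbene ring expansion of silyl enol ethers. Purchased 6-bromo-2,2-dimethylchroman is borylated (B2pin2, Pd(dppf)Cl2, KOAc, dioxane, 80 °C) to 2-(2,2-dimethylchroman-6-yl)-4,4,5,5-tetramethyl-1,3,2-dioxaborolane F4. Suzuki coupling of F3 with F4 (Pd(PPh3)4, K2CO3, dioxane/H2O, 80 °C) gives 3-(2,2-dimethylchroman-6-yl)-7-(triisopropylsilyloxy)-4H-chromen-4-one F5, and TBAF in THF frees 3-(2,2-dimethylchroman-6-yl)-7-hydroxy-4H-chromen-4-one F6. O-Allylation of F6 with 2 under the conditions of step 1 then gives 14; the allyl ether is deliberately introduced only after the last palladium-catalysed coupling.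

Step 9. At the temperature the rearrangement needs, the α-aryl ketone may enolise and lose enantiomeric purity, and part of the allyl group may migrate to C6. The fallback sets out from 14 and comes back at 19; it moves the rearrangement in front of the stereocentre. Heating 14 in N,N-diethylaniline (180 °C) takes it through isoflavone ortho-dienone F7 to 3-(2,2-dimethylchroman-6-yl)-7-hydroxy-8-(3-methylbut-2-en-1-yl)-4H-chromen-4-one F8, and any C6 isomer is removed at this achiral stage. Silylation (TBSCl, imidazole, DMF) gives its 7-O-tert-butyldimethylsilyl ether F9. Transfer hydrogenation as in step 7 passes through racemising isoflavanone silyl ether F10 to (3R,4R)-isoflavan-4-ol silyl ether F11, and Dess–Martin oxidation as in step 8 gives (3R)-isoflavanone silyl ether F12. Et3N·3HF in MeCN at 0 °C, a weakly acidic fluoride source, removes the silyl group without enolising C3 or cyclising the prenylphenol and gives 19.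

Step 1. The allylpalladium intermediate may equilibrate the branched ether to the linear prenyl ether, or the acidic C2 methylene may be C-allylated. The fallback sets out from 1 and comes back at 3; it uses no allylpalladium species. Compound 1 is alkylated with 3-chloro-3-methylbut-1-yne (K2CO3, KI, CuI cat., acetone, 50 °C) to 6-[(2-methylbut-3-yn-2-yl)oxy]-1-benzofuran-3(2H)-one F13, and semihydrogenation (H2, Pd/CaCO3 poisoned with Pb(OAc)2, quinoline, EtOAc, rt) gives 3 with the tertiary connectivity fixed.

**Further compounds**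

F1 | step 6 | 3,6-bis(triisopropylsilyloxy)-1-benzofuran | CC(C)[Si](C(C)C)(C(C)C)Oc1ccc2c(O[Si](C(C)C)(C(C)C)C(C)C)coc2c1
F2 | step 6 | 1,1-dibromo-4,6b-bis(triisopropylsilyloxy)-1a,6b-dihydro-1H-cyclopropa[b][1]benzofuran (not isolated) | BrC1(Br)C2Oc3cc(O[Si](C(C)C)(C(C)C)C(C)C)ccc3C12O[Si](C(C)C)(C(C)C)C(C)C
F3 | step 6 | 3-bromo-7-(triisopropylsilyloxy)-4H-chromen-4-one | O=c1c(Br)coc2cc(O[Si](C(C)C)(C(C)C)C(C)C)ccc12
F4 | step 6 | 2-(2,2-dimethylchroman-6-yl)-4,4,5,5-tetramethyl-1,3,2-dioxaborolane | CC1(C)CCc2cc(B3OC(C)(C)C(C)(C)O3)ccc2O1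
F5 | step 6 | 3-(2,2-dimethylchroman-6-yl)-7-(triisopropylsilyloxy)-4H-chromen-4-one | O=c1c(-c2ccc3OC(C)(C)CCc3c2)coc2cc(O[Si](C(C)C)(C(C)C)C(C)C)ccc12
F6 | step 6 | 3-(2,2-dimethylchroman-6-yl)-7-hydroxy-4H-chromen-4-one | O=c1c(-c2ccc3OC(C)(C)CCc3c2)coc2cc(O)ccc12
F7 | step 9 | 3-(2,2-dimethylchroman-6-yl)-8-(3-methylbut-2-en-1-yl)-4H-chromene-4,7(8H)-dione (ortho-dienone, not isolated) | CC(C)=CCC1C(=O)C=CC2=C1OC=C(c1ccc3c(c1)CCC(C)(C)O3)C2=O
F8 | step 9 | 3-(2,2-dimethylchroman-6-yl)-7-hydroxy-8-(3-methylbut-2-en-1-yl)-4H-chromen-4-one | CC(C)=CCc1c(O)ccc2c1occ(-c1ccc3c(c1)CCC(C)(C)O3)c2=O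
F9 | step 9 | 7-[(tert-butyldimethylsilyl)oxy]-3-(2,2-dimethylchroman-6-yl)-8-(3-methylbut-2-en-1-yl)-4H-chromen-4-one | CC(C)=CCc1c(O[Si](C)(C)C(C)(C)C)ccc2c1occ(-c1ccc3c(c1)CCC(C)(C)O3)c2=O
F10 | step 9 | 7-[(tert-butyldimethylsilyl)oxy]-3-(2,2-dimethylchroman-6-yl)-8-(3-methylbut-2-en-1-yl)chroman-4-one, racemising at C3 (not isolated) | CC(C)=CCc1c(O[Si](C)(C)C(C)(C)C)ccc2c1OCC(c1ccc3c(c1)CCC(C)(C)O3)C2=O
F11 | step 9 | (3R,4R)-7-[(tert-butyldimethylsilyl)oxy]-3-(2,2-dimethylchroman-6-yl)-8-(3-methylbut-2-en-1-yl)chroman-4-ol | CC(C)=CCc1c(O[Si](C)(C)C(C)(C)C)ccc2c1OC[C@@H](c1ccc3c(c1)CCC(C)(C)O3)[C@H]2O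
F12 | step 9 | (3R)-7-[(tert-butyldimethylsilyl)oxy]-3-(2,2-dimethylchroman-6-yl)-8-(3-methylbut-2-en-1-yl)chroman-4-one | CC(C)=CCc1c(O[Si](C)(C)C(C)(C)C)ccc2c1OC[C@@H](c1ccc3c(c1)CCC(C)(C)O3)C2=O
F13 | step 1 | 6-[(2-methylbut-3-yn-2-yl)oxy]-1-benzofuran-3(2H)-one | C#CC(C)(C)Oc1ccc2C(=O)COc2c1
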